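**Retrosynthetic overview**
1. The side chain is attached last: C-12–C-13 by B-alkyl Suzuki–Miyaura coupling of a C-9 vinyl group with (2Z)-4-acetoxy-3-iodobut-2-enoic acid; the C-17 aldehyde is released at the very end from its dimethyl acetal.
2. Ring B (second ring, formed together with a temporary γ-lactone): double Michael addition of an acetylcyclohexene dienolate to an enantiopure 5-menthyloxybutenolide (C-7–C-8 and C-9–C-10); the C-6 ketone then gives the 6,7-alkene via its enol triflate.
3. Ring A (first ring): [3+3] Michael/Wittig annulation of 3-isopropylidenepentane-2,4-dione with allylidenetriphenylphosphorane, which forms C-3–C-4 and C-1–C-10 in one operation.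
4. Enabling feature: in ring A the gem-dimethyl carbon C-4 and the methyl-bearing C-10 are 1,3-related across C-5, the carbon that carries C-6 of ring B. C-4/C-5/C-10 is thus the acceptor carbon/central carbon/methyl-ketone carbon of an isopropylidene 1,3-diketone (its second acetyl group is C-6/C-7), and the three CH2 groups C-1 to C-3 are an allyl ylide whose two termini react as nucleophiles in turn.
5. Order of ring formation: ring A (step 2), then ring B with the temporary lactone (step 5), which is opened in step 6.

Key step: step 2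

Remark: labdane numbering is used (decalin C-1 to C-10, C-17 on C-8, side chain C-11 to C-16 on C-9, C-20 on C-10; α = face opposite to C-20); the sense of induction in step 5 is taken from the anti-to-alkoxy addition known for 5-alkoxybutenolides combined with an endo-like ring closure (with the opposite closure the (5R)-l-menthyl butenolide would be used); 5-hydroxyfuran-2(5H)-one and 4-hydroxybut-2-ynoic acid are taken as catalogue chemicals.

**Step 1**
Reactants: 1 acetone; 2 pentane-2,4-dione
Product: 3 3-(propan-2-ylidene)pentane-2,4-dione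
Conditions: TiCl4, pyridine, THF, 0 °C to rt
Reagents that add atoms: none
Why: Knoevenagel condensation under TiCl4/pyridine, which activates the ketone and binds the water formed, should give the hindered tetrasubstituted alkylidene diketone; no stereocentre is formed.

**Step 2**
Reactants: 3 3-(propan-2-ylidene)pentane-2,4-dione; 4 allyltriphenylphosphonium bromide
Product: 8 1-(2,6,6-trimethylcyclohexa-1,3-dien-1-yl)ethan-1-one, via allylidenetriphenylphosphorane 5 (not isolated), via vinylphosphonium diketone enolate 6 (not isolated), via 1-(2,6,6-trimethylcyclohexa-2,4-dien-1-yl)ethan-1-one 7 (not isolated)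
Conditions: 4, n-BuLi, THF, −78 to 0 °C; 3, −78 °C to reflux; then DBU (0.2 equiv), rt
Reagents that add atoms: none
Why: The γ-carbon (C-3) of the ambident allyl ylide 5 should add in Michael fashion to the doubly activated isopropylidene carbon (C-4) and create the quaternary gem-dimethyl centre (6); proton transfer from the diketone enolate regenerates a vinylogous ylide whose ylide carbon (C-1) undergoes intramolecular Wittig olefination with one acetyl carbonyl (C-10) to give 7, and DBU then moves the diene into conjugation with the remaining acetyl group. The closest known reaction type is the Michael addition/intramolecular Wittig [3+3] annulation of allylidenetriphenylphosphorane with 2-alkylidene-3-oxo esters, which gives 2,6,6-trimethylcyclohexadiene carboxylates. Ring A is closed by 6-exo-trig attack of the ylide carbon on the exocyclic C=O (oxaphosphetane, then loss of Ph3PO), the bond to C-4 having been made intermolecularly just before. No stereocentre is formed (8 is achiral), so no stereocontrol is needed. The step needs γ- instead of α-attack of the ylide and conjugate instead of direct carbonyl attack: the soft, unhindered γ-terminus and the twisted, cross-conjugated acetyl groups of 3 favour the vinylogous Michael path, and the two acetyl groups are equivalent, so the ring closure has no regiochemical choice.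

**Step 3**
Reactants: 8 1-(2,6,6-trimethylcyclohexa-1,3-dien-1-yl)ethan-1-one
Product: 9 1-(2,6,6-trimethylcyclohex-1-en-1-yl)ethan-1-one
Conditions: H2 (1 atm), RhCl(PPh3)3 (5 mol %), benzene–EtOH, rt
Reagents that add atoms: none
Why: Homogeneous hydrogenation with this catalyst should reduce only the unhindered cis-disubstituted C-1/C-2 alkene and leave the tetrasubstituted, acyl-conjugated C-5/C-10 alkene untouched.

**Step 4**
Reactants: 10 5-hydroxyfuran-2(5H)-one; 11 (1S,2R,5S)-(+)-menthol
Product: 12 (5S)-5-{[(1S,2R,5S)-5-methyl-2-(propan-2-yl)cyclohexyl]oxy}furan-2(5H)-one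
Conditions: TsOH (cat.), toluene, reflux with azeotropic removal of water; crystallization from light petroleum, mother liquor re-equilibrated with TsOH
Reagents that add atoms: none
Why: Acid-catalysed acetalization via the cyclic oxocarbenium ion lets the two C-5 epimers interconvert while the (5S) epimer crystallizes (crystallization-induced diastereomer transformation), which fixes the acetal stereocentre that later controls C-8.

**Step 5**
Reactants: 9 1-(2,6,6-trimethylcyclohex-1-en-1-yl)ethan-1-one; 12 (5S)-5-menthyloxybutenolide
Product: 15 (17S)-17-[(1S,2R,5S)-menthyloxy]-6-oxo-12,13,14,15,16-pentanor-5αH,8βH,9βH-labdano-11,17-lactone, via lithium dienolate 13 (not isolated), via mono-Michael lactone enolate 14 (not isolated)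
Conditions: LiN(i-Pr)2, THF, −78 °C; 12, −78 to 0 °C; aq. NH4Cl; crystallization to one diastereomer
Reagents that add atoms: none
Why: This is a double Michael addition (anionic formal Diels–Alder) of the type known for kinetic enolates of 1-acetylcycloalkenes: C-7 of 13 should add to the butenolide β-carbon anti to the menthyloxy group (sets C-8), enolate 14 should close onto C-10 through a lithium-chelated endo-like arrangement that keeps the lactone opposite to the C-10 methyl (sets C-9 and the quaternary C-10), and axial protonation at C-5 anti to that methyl should give the trans ring fusion.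

**Step 6**
Reactants: 15 keto lactone acetal
Product: 17 methyl 17,17-dimethoxy-6-oxo-12,13,14,15,16-pentanor-5αH,8βH,9αH-labdan-11-oate, via keto aldehyde ester 16 (not isolated)
Conditions: NaOMe, MeOH, 0 to 50 °C; then AcCl (excess over NaOMe), HC(OMe)3, MeOH, rt
Reagents that add atoms: sodium methoxide [Na+].[O-]C; methanol CO
Why: Methoxide should open the lactone at C-11 and the hemiacetal anion left at C-17 should expel mentholate to give 16, in which C-5, C-8 and C-9 are all enolizable and should equilibrate relative to the fixed C-10 to the trans-fused, trans-diequatorial arrangement (8α-formyl, 9β-ester); acidified methanol then acetalizes only the aldehyde because the C-6 ketone is flanked by the neopentyl C-5 (lactone methanolysis, thermodynamic epimerization, acetalization).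

**Step 7**
Reactants: 17 keto ester acetal
Product: 19 methyl 17,17-dimethoxy-6-(trifluoromethylsulfonyloxy)-12,13,14,15,16-pentanor-5αH,8βH,9αH-labd-6-en-11-oate, via potassium enolate 18 (not isolated)
Conditions: KN(SiMe3)2, THF, −78 °C; PhNTf2, −78 to 0 °C
Reagents that add atoms: N-phenylbis(trifluoromethanesulfonimide) O=S(=O)(N(c1ccccc1)S(=O)(=O)C(F)(F)F)C(F)(F)F
Why: Kinetic deprotonation should occur at C-7, the only unhindered α-CH2 (C-5 is tertiary and shielded by C-4 and C-10, and the ester α-hydrogen at C-9 is far less acidic), and O-sulfonylation of 18 fixes the enol triflate regiochemistry for the 6,7-alkene without touching a stereocentre.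

**Step 8**
Reactants: 19 enol triflate
Product: 20 methyl 17,17-dimethoxy-12,13,14,15,16-pentanor-5αH,8βH,9αH-labd-6-en-11-oate
Conditions: Pd(OAc)2 (5 mol %), PPh3, n-Bu3N, HCO2H, DMF, 60 °C
Reagents that add atoms: none
Why: Palladium-catalysed formate reduction of the enol triflate (oxidative addition, formate for triflate exchange, loss of CO2, reductive elimination) should replace OTf by H and leave the ester, the acetal and the allylic stereocentres C-5 and C-8 untouched.

**Step 9**
Reactants: 20 ester acetal
Product: 21 17,17-dimethoxy-12,13,14,15,16-pentanor-5αH,8βH,9αH-labd-6-en-11-al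
Conditions: i-Bu2AlH, toluene, −78 °C; aq. potassium sodium tartrate
Reagents that add atoms: none
Why: Partial ester reduction at low temperature should stop at the aluminium hemiacetal, which the neopentyl environment next to C-10 stabilizes, and give the aldehyde on work-up with the equatorial C-9 configuration retained.

**Step 10**
Reactants: 21 aldehyde acetal
Product: 22 17,17-dimethoxy-13,14,15,16-tetranor-5αH,8βH,9αH-labda-6,11-diene
Conditions: Ph3PCH3Br, KOt-Bu, THF, 0 °C to rt
Reagents that add atoms: methyltriphenylphosphonium bromide C[P+](c1ccccc1)(c1ccccc1)c1ccccc1.[Br-]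
Why: Wittig methylenation with the non-stabilized ylide should convert the hindered aldehyde into the vinyl group (C-11=C-12) without a new stereocentre and without epimerizing C-9.

**Step 11**
Reactants: 23 4-hydroxybut-2-ynoic acid
Product: 24 (2Z)-4-hydroxy-3-iodobut-2-enoic acid
Conditions: NaI, AcOH, 70 °C
Reagents that add atoms: sodium iodide [Na+].[I-]
Why: Conjugate addition of iodide to the ynoic acid followed by anti protonation (hydroiodination of alkynoic acids) should give the (Z)-3-iodo acid, which fixes the later 13E geometry and cannot lactonize because the hydroxymethyl group is trans to the carboxyl.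

**Step 12**
Reactants: 24 (2Z)-4-hydroxy-3-iodobut-2-enoic acid
Product: 25 (2Z)-4-(acetyloxy)-3-iodobut-2-enoic acid
Conditions: Ac2O, pyridine, DMAP (cat.), CH2Cl2, 0 °C; then H2O
Reagents that add atoms: acetic anhydride CC(=O)OC(C)=O
Why: Acylation of the primary alcohol under nucleophilic catalysis should give the acetate, the mixed anhydride formed at the carboxyl group being hydrolysed in the aqueous quench.

**Step 13**
Reactants: 22 vinyl acetal; 25 (2Z)-4-(acetyloxy)-3-iodobut-2-enoic acid
Product: 27 (13E)-16-acetoxy-17,17-dimethoxylabda-6,13-dien-15-oic acid, via B-alkyl-9-BBN 26 (not isolated)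
Conditions: 9-BBN-H, THF, 0 °C to rt; then 25 (as caesium salt), PdCl2(dppf) (5 mol %), AsPh3, Cs2CO3, DMF–H2O, rt; acidify to pH 4
Reagents that add atoms: none
Why: 9-BBN-H should hydroborate only the monosubstituted vinyl group (boron at C-12) and not the hindered ring alkene, and the B-alkyl Suzuki–Miyaura coupling proceeds with retention of the iodoalkene geometry, so that C-12 ends cis to the carboxyl and the acetoxymethyl group trans (13E).

**Step 14**
Reactants: 27 acetal acid
Product: 28 (13E)-16-acetoxy-17-oxolabda-6,13-dien-15-oic acid (5R,8S,9R,10S)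
Conditions: PPTS (0.2 equiv), acetone–H2O, rt
Reagents that add atoms: water O
Why: Mild acid-catalysed acetal hydrolysis (oxocarbenium ion, hemiacetal) should release the aldehyde at a pH at which the β,γ-unsaturated aldehyde does not enolize, so that the C-8 configuration and the 6,7-position of the alkene are kept while acetate and acid stay intact.

**Compound list**
1 | acetone | CC(C)=O | starting material
2 | pentane-2,4-dione | CC(=O)CC(C)=O | starting material
3 | 3-(propan-2-ylidene)pentane-2,4-dione | CC(=O)C(C(C)=O)=C(C)C | intermediate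
4 | allyltriphenylphosphonium bromide | C=CC[P+](c1ccccc1)(c1ccccc1)c1ccccc1.[Br-] | starting material
5 | allylidenetriphenylphosphorane | C=CC=P(c1ccccc1)(c1ccccc1)c1ccccc1 | intermediate
6 | vinylphosphonium diketone enolate (zwitterion from γ-Michael addition) | CC(=O)C(=C(C)[O-])C(C)(C)C/C=C/[P+](c1ccccc1)(c1ccccc1)c1ccccc1 | intermediate
7 | 1-(2,6,6-trimethylcyclohexa-2,4-dien-1-yl)ethan-1-one (racemic) | CC(=O)C1C(C)=CC=CC1(C)C | intermediate
8 | 1-(2,6,6-trimethylcyclohexa-1,3-dien-1-yl)ethan-1-one | CC(=O)C1=C(C)C=CCC1(C)C | intermediate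
9 | 1-(2,6,6-trimethylcyclohex-1-en-1-yl)ethan-1-one | CC(=O)C1=C(C)CCCC1(C)C | intermediate
10 | 5-hydroxyfuran-2(5H)-one (racemic) | OC1OC(=O)C=C1 | starting material
11 | (1S,2R,5S)-(+)-menthol | CC(C)[C@H]1CC[C@H](C)C[C@@H]1O | starting material
12 | (5S)-5-{[(1S,2R,5S)-5-methyl-2-(propan-2-yl)cyclohexyl]oxy}furan-2(5H)-one | O=C1C=C[C@@H](O[C@H]2C[C@@H](C)CC[C@@H]2C(C)C)O1 | intermediate
13 | lithium 1-(2,6,6-trimethylcyclohex-1-en-1-yl)ethenolate | [Li+].[O-]C(=C)C1=C(C)CCCC1(C)C | intermediate
14 | lithium lactone enolate of the mono-Michael adduct (C-7–C-8 bond formed, 8S, 17S) | [Li+].[O-]C1=C[C@H](CC(=O)C2=C(C)CCCC2(C)C)[C@@H](O[C@H]3C[C@@H](C)CC[C@@H]3C(C)C)O1 | intermediate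
15 | (17S)-17-[(1S,2R,5S)-menthyloxy]-6-oxo-12,13,14,15,16-pentanor-5αH,8βH,9βH-labdano-11,17-lactone (trans-decalin, lactone on the α-face) | O=C1O[C@H](O[C@H]4C[C@@H](C)CC[C@@H]4C(C)C)[C@H]2CC(=O)[C@@H]3C(C)(C)CCC[C@@]3(C)[C@@H]12 | intermediate
16 | methyl 6,17-dioxo-12,13,14,15,16-pentanor-5αH,8βH,9αH-labdan-11-oate (8α-formyl, 9β-ester) | COC(=O)[C@@H]1[C@@H](C=O)CC(=O)[C@@H]2C(C)(C)CCC[C@@]12C | intermediate
17 | methyl 17,17-dimethoxy-6-oxo-12,13,14,15,16-pentanor-5αH,8βH,9αH-labdan-11-oate | COC(=O)[C@@H]1[C@@H](C(OC)OC)CC(=O)[C@@H]2C(C)(C)CCC[C@@]12C | intermediate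
18 | potassium C-6/C-7 enolate of 17 | [K+].COC(=O)[C@@H]1[C@@H](C(OC)OC)C=C([O-])[C@@H]2C(C)(C)CCC[C@@]12C | intermediate
19 | methyl 17,17-dimethoxy-6-(trifluoromethylsulfonyloxy)-12,13,14,15,16-pentanor-5αH,8βH,9αH-labd-6-en-11-oate | COC(=O)[C@@H]1[C@@H](C(OC)OC)C=C(OS(=O)(=O)C(F)(F)F)[C@@H]2C(C)(C)CCC[C@@]12C | intermediate
20 | methyl 17,17-dimethoxy-12,13,14,15,16-pentanor-5αH,8βH,9αH-labd-6-en-11-oate | COC(=O)[C@@H]1[C@@H](C(OC)OC)C=C[C@@H]2C(C)(C)CCC[C@@]12C | intermediate
21 | 17,17-dimethoxy-12,13,14,15,16-pentanor-5αH,8βH,9αH-labd-6-en-11-al | O=C[C@@H]1[C@@H](C(OC)OC)C=C[C@@H]2C(C)(C)CCC[C@@]12C | intermediate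
22 | 17,17-dimethoxy-13,14,15,16-tetranor-5αH,8βH,9αH-labda-6,11-diene | C=C[C@@H]1[C@@H](C(OC)OC)C=C[C@@H]2C(C)(C)CCC[C@@]12C | intermediate
23 | 4-hydroxybut-2-ynoic acid | OCC#CC(=O)O | starting material
24 | (2Z)-4-hydroxy-3-iodobut-2-enoic acid | OC/C(I)=C/C(=O)O | intermediate
25 | (2Z)-4-(acetyloxy)-3-iodobut-2-enoic acid | CC(=O)OC/C(I)=C/C(=O)O | intermediate
26 | B-alkyl-9-BBN from 22 (boron on C-12) | C(C[C@@H]1[C@@H](C(OC)OC)C=C[C@@H]2C(C)(C)CCC[C@@]12C)B1C2CCCC1CCC2 | intermediate
27 | (13E)-16-acetoxy-17,17-dimethoxylabda-6,13-dien-15-oic acid (5αH,8βH,9αH) | CC(=O)OC/C(=C/C(=O)O)CC[C@@H]1[C@@H](C(OC)OC)C=C[C@@H]2C(C)(C)CCC[C@@]12C | intermediate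
28 | (13E)-16-acetoxy-17-oxolabda-6,13-dien-15-oic acid, (5R,8S,9R,10S) | CC(=O)OC/C(=C/C(=O)O)CC[C@@H]1[C@@H](C=O)C=C[C@@H]2C(C)(C)CCC[C@@]12C | target

**Step count**
Total step count: 14. Longest linear sequence: 11 (steps 1, 2, 3, 5, 6, 7, 8, 9, 10, 13, 14).

**Steps most likely to fail**

Step 5. The ring closure onto the twisted, tetrasubstituted enone (formation of the quaternary C-10) may stall after the first Michael addition, or the endo-like and facial selectivity may erode. The fallback is the concerted cycloaddition. It sets out from 9, which would be converted (LiN(i-Pr)2, t-BuMe2SiCl, THF–DMPU, −78 °C) into the silyl dienol ether tert-butyldimethyl{[1-(2,6,6-trimethylcyclohex-1-en-1-yl)ethenyl]oxy}silane F1. F1 should undergo a Diels–Alder reaction with 12 under 12 kbar (CH2Cl2, rt) or at 110 °C in toluene, endo and anti to the menthyloxy group, to give the 6-silyl enol ether of the cycloadduct F2. Bu4NF/AcOH would then protonate C-5 from the α-face and give 15, where the route is rejoined.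

Step 2. The ylide may attack an acetyl carbonyl directly, or the sequence may stall at the very stable diketone enolate 6 because proton transfer back to the ylide is unfavourable. The fallback uses the keto ester class for which this annulation is established. It sets out from 1, which would be condensed with ethyl 3-oxobutanoate (ZnCl2, Ac2O) to ethyl 2-acetyl-3-methylbut-2-enoate F3. Annulation of F3 with the ylide from 4 should give ethyl 2,6,6-trimethylcyclohexa-1,3-diene-1-carboxylate F4. Hydrogenation (H2, RhCl(PPh3)3) would give ethyl 2,6,6-trimethylcyclohex-1-ene-1-carboxylate F5, and saponification (KOH, ethylene glycol, 150 °C) would give 2,6,6-trimethylcyclohex-1-ene-1-carboxylic acid F6. Addition of MeLi (2 equiv, Et2O, 0 °C) to F6 should give 9, where the route is rejoined.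

Step 6. The thermodynamic preference for the equatorial 9β-ester may be incomplete, since the axial and equatorial positions next to the quaternary C-10 are close in energy. The fallback sets C-9 under kinetic control. It sets out from 15: step 6 would be run as written and would give 17 together with its C-9 epimer methyl 17,17-dimethoxy-6-oxo-12,13,14,15,16-pentanor-5αH,8βH,9βH-labdan-11-oate F7. The mixture would be taken through steps 7 and 8, which give the 9-epimeric enol triflate F8 and the 9-epimeric alkene ester F9 beside 19 and 20. Deprotonation (LiN(i-Pr)2, THF, −78 °C) converts both epimers into the same lithium ester enolate F10. Protonation of F10 with 2,6-di-tert-butylphenol from the α-face, anti to the C-10 methyl, should give 20, where the route is rejoined.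

**Further compounds**
F1 | step 5 | tert-butyldimethyl{[1-(2,6,6-trimethylcyclohex-1-en-1-yl)ethenyl]oxy}silane | C=C(O[Si](C)(C)C(C)(C)C)C1=C(C)CCCC1(C)C
F2 | step 5 | 6-(tert-butyldimethylsilyloxy)-5(6)-ene cycloadduct (silyl enol ether of 15) | O=C1O[C@H](O[C@H]4C[C@@H](C)CC[C@@H]4C(C)C)[C@H]2CC(O[Si](C)(C)C(C)(C)C)=C3C(C)(C)CCC[C@@]3(C)[C@@H]12
F3 | step 2 | ethyl 2-acetyl-3-methylbut-2-enoate | CCOC(=O)C(C(C)=O)=C(C)C
F4 | step 2 | ethyl 2,6,6-trimethylcyclohexa-1,3-diene-1-carboxylate | CCOC(=O)C1=C(C)C=CCC1(C)C
F5 | step 2 | ethyl 2,6,6-trimethylcyclohex-1-ene-1-carboxylate | CCOC(=O)C1=C(C)CCCC1(C)C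
F6 | step 2 | 2,6,6-trimethylcyclohex-1-ene-1-carboxylic acid | OC(=O)C1=C(C)CCCC1(C)C
F7 | step 6 | methyl 17,17-dimethoxy-6-oxo-12,13,14,15,16-pentanor-5αH,8βH,9βH-labdan-11-oate (9-epimer of 17) | COC(=O)[C@H]1[C@@H](C(OC)OC)CC(=O)[C@@H]2C(C)(C)CCC[C@@]12C
F8 | step 6 | 9-epimer of enol triflate 19 | COC(=O)[C@H]1[C@@H](C(OC)OC)C=C(OS(=O)(=O)C(F)(F)F)[C@@H]2C(C)(C)CCC[C@@]12C
F9 | step 6 | 9-epimer of alkene ester 20 | COC(=O)[C@H]1[C@@H](C(OC)OC)C=C[C@@H]2C(C)(C)CCC[C@@]12C
F10 | step 6 | lithium ester enolate (C-9 planar) | [Li+].COC([O-])=C1[C@@H](C(OC)OC)C=C[C@@H]2C(C)(C)CCC[C@@]12C
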